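**Retrosynthetic overview**
1. Feature used: in ring A, C2(OH)–C3(Cl)–C4(OMe)–C5(H) carries the oxygen and chlorine pattern of methyl 2-chloroacetoacetate. C1, C6, the depside carbonyl C7 and the C6 pentyl chain together are the eight carbons of oct-2-ynoic acid.
2. Last disconnections: the ring B carboxylic acid comes from an allyl ester and the ring B C2 hydroxyl from a tert-butyldimethylsilyl ether.
3. Key disconnection: ring A is opened at C1–C2 and C5–C6 (retro-[4+2] after adding back methanol). This gives a 2-chloro vinylketene silyl acetal and the ring B aryl oct-2-ynoate, so the depside C–O bond is in place before ring A exists.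
4. The aryl ynoate comes from olivetolic acid by allylation, 4-O-acylation and 2-O-silylation. The diene comes from methyl 2-chloroacetoacetate by O-methylation and dienolate silylation.
5. Ring order: ring B is bought intact, and ring A is the only ring built, in step 6.

Key step: step 6

Assumption: the C=C geometry of the enol ether and of the ketene acetal in the diene line is not controlled. One isomer of each is drawn, and both double bonds end inside aromatic ring A, so the outcome does not depend on it.

**Step 1**
Reactants: 1 olivetolic acid; 2 allyl bromide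
Product: 3 allyl 2,4-dihydroxy-6-pentylbenzoate
Conditions: KHCO3, DMF, rt
Reagents that add atoms: none
Why: Carboxylate O-alkylation (SN2): KHCO3 deprotonates only the carboxylic acid, so allyl bromide esterifies it and leaves both phenols free, and room temperature avoids decarboxylation of the 2-hydroxybenzoic acid.

**Step 2**
Reactants: 3 allyl 2,4-dihydroxy-6-pentylbenzoate; 4 oct-2-ynoic acid
Product: 5 allyl 2-hydroxy-4-(oct-2-ynoyloxy)-6-pentylbenzoate
Conditions: DCC, DMAP (5 mol %), CH2Cl2, 0 °C
Reagents that add atoms: none
Why: Steglich esterification, the usual way to aryl alk-2-ynoates: the C2 hydroxyl of 3 is locked in a hydrogen bond to the ester carbonyl and is the poorer nucleophile, so the unhindered acyl donor from 4 goes to the free C4 hydroxyl, and low temperature with little DMAP holds back conjugate addition to the alkyne.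

**Step 3**
Reactants: 5 allyl 2-hydroxy-4-(oct-2-ynoyloxy)-6-pentylbenzoate
Product: 6 allyl 2-(tert-butyldimethylsilyloxy)-4-(oct-2-ynoyloxy)-6-pentylbenzoate
Conditions: TBSOTf, 2,6-lutidine, CH2Cl2, 0 °C
Reagents that add atoms: tert-butyldimethylsilyl trifluoromethanesulfonate, CC(C)(C)[Si](C)(C)OS(=O)(=O)C(F)(F)F
Why: Silyl ether formation with a silyl triflate: the strongly electrophilic TBSOTf overcomes the hydrogen bond of the chelated phenol, while the hindered, non-nucleophilic 2,6-lutidine cannot attack the activated aryl ynoate or isomerise it to an allenoate.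

**Step 4**
Reactants: 7 methyl 2-chloroacetoacetate
Product: 9 methyl (Z)-2-chloro-3-methoxybut-2-enoate, via dimethyl ketal 8 (not isolated)
Conditions: HC(OMe)3, cat. H2SO4, MeOH, 55 °C; then distillation under reduced pressure
Reagents that add atoms: trimethyl orthoformate, COC(OC)OC
Why: Acid-catalysed ketalisation with an orthoester followed by elimination of methanol, the standard conversion of acetoacetates into 3-methoxybut-2-enoates; the conjugated enol ether is the thermodynamic product, and any deconjugated isomer would give the same dienolate in step 5.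

**Step 5**
Reactants: 9 methyl (Z)-2-chloro-3-methoxybut-2-enoate
Product: 11 (1E)-2-chloro-1,3-dimethoxy-1-(trimethylsilyloxy)buta-1,3-diene, via lithium dienolate 10 (not isolated)
Conditions: LiN(iPr)2, THF, −78 °C; Me3SiCl, −78 °C → rt; pentane, filtration under Ar, Kugelrohr distillation
Reagents that add atoms: chlorotrimethylsilane, C[Si](C)(C)Cl
Why: Kinetic γ-deprotonation of a β-alkoxy enoate to its extended dienolate and O-silylation with the hard electrophile Me3SiCl, the standard preparation of vinylketene silyl acetals; the methyl group is the only acidic site, and α-chloro ester enolates hold at −78 °C.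

**Step 6**
Reactants: 6 allyl 2-(tert-butyldimethylsilyloxy)-4-(oct-2-ynoyloxy)-6-pentylbenzoate; 11 (1E)-2-chloro-1,3-dimethoxy-1-(trimethylsilyloxy)buta-1,3-diene
Product: 14 allyl 2-(tert-butyldimethylsilyloxy)-4-[(3-chloro-2-hydroxy-4-methoxy-6-pentylbenzoyl)oxy]-6-pentylbenzoate, via cyclohexadiene cycloadduct 12 (not isolated), via aryl trimethylsilyl ether 13 (not isolated)
Conditions: 11 (3 equiv, in portions), o-xylene (minimal), 140 °C, sealed tube, Ar; then 1 M HCl, THF, rt
Reagents that add atoms: none
Why: This is the Diels–Alder benzannulation of a 1,1,3-trioxygenated butadiene (vinylketene silyl acetal) with an alkynoate, a known thermal route to resorcylates from β-alkyl ynoates; the new variables are the 2-chloro substituent on the diene and the aryl ester, which lowers the alkyne LUMO relative to an alkyl ester. The CH2 terminus of 11, which has the largest HOMO coefficient, bonds to the pentyl-bearing β-carbon of 6 (C5–C6 bond) and the ketene acetal carbon bonds to the α-carbon (C1–C2 bond), either in one asynchronous [4+2] event or by a vinylogous Mukaiyama–Michael addition followed by 6-exo-trig capture of the silyloxy oxocarbenium ion by the allenolate carbon, and both paths close the six-membered carbocycle of 12. The regiochemistry needed (hydroxyl next to C7, pentyl on the other flank) is secured by this matched polarisation, and chemoselectivity is secured because the allyl C=C and ring B are not electron-poor. The C(OMe)(OSiMe3) carbon of 12 is the only stereocentre formed; it is racemic and vanishes when methanol is lost from C2 and C5 to give 13, so no stereocontrol is required and either geometry of 11 converges. Dilute acid collapses any remaining ketal through the dienone tautomer and cleaves the labile aryl O–SiMe3 bond, while the bulkier ring B silyl ether, the allyl ester and the C4 methyl ether persist. Because C2–C5 arrive as one pre-functionalised block, the C3 chlorine never has to be placed by electrophilic substitution, which in resorcylates tends to go to C5.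

**Step 7**
Reactants: 14 allyl 2-(tert-butyldimethylsilyloxy)-4-[(3-chloro-2-hydroxy-4-methoxy-6-pentylbenzoyl)oxy]-6-pentylbenzoate
Product: 15 allyl 4-[(3-chloro-2-hydroxy-4-methoxy-6-pentylbenzoyl)oxy]-2-hydroxy-6-pentylbenzoate
Conditions: HF·pyridine, THF, 0 °C → rt (plastic vessel)
Reagents that add atoms: none
Why: Fluoride-induced desilylation under weakly acidic conditions: HF·pyridine attacks the silicon of the aryl silyl ether without forming basic fluoride or phenoxide, so the depside ester, the allyl ester, the methyl ether and the aryl chloride are untouched.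

**Step 8**
Reactants: 15 allyl 4-[(3-chloro-2-hydroxy-4-methoxy-6-pentylbenzoyl)oxy]-2-hydroxy-6-pentylbenzoate
Product: 16 4-[(3-chloro-2-hydroxy-4-methoxy-6-pentylbenzoyl)oxy]-2-hydroxy-6-pentylbenzoic acid (target)
Conditions: Pd(PPh3)4 (5 mol %), morpholine, THF, rt; then cold 1 M HCl wash
Reagents that add atoms: none
Why: Tsuji–Trost deallylation: zerovalent palladium ionises the allyl ester to a π-allyl complex and the carboxylate, morpholine captures the allyl unit, and at room temperature the doubly ortho-substituted depside ester resists aminolysis, the aryl chloride does not undergo oxidative addition and the acid does not decarboxylate.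

**Compound list**
1 | olivetolic acid (2,4-dihydroxy-6-pentylbenzoic acid) | CCCCCc1cc(O)cc(O)c1C(=O)O | starting material
2 | allyl bromide | C=CCBr | starting material
3 | allyl 2,4-dihydroxy-6-pentylbenzoate | CCCCCc1cc(O)cc(O)c1C(=O)OCC=C | intermediate
4 | oct-2-ynoic acid | CCCCCC#CC(=O)O | starting material
5 | allyl 2-hydroxy-4-(oct-2-ynoyloxy)-6-pentylbenzoate | CCCCCC#CC(=O)Oc1cc(CCCCC)c(C(=O)OCC=C)c(O)c1 | intermediate
6 | allyl 2-(tert-butyldimethylsilyloxy)-4-(oct-2-ynoyloxy)-6-pentylbenzoate | CCCCCC#CC(=O)Oc1cc(CCCCC)c(C(=O)OCC=C)c(O[Si](C)(C)C(C)(C)C)c1 | intermediate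
7 | methyl 2-chloroacetoacetate | CC(=O)C(Cl)C(=O)OC | starting material
8 | methyl 2-chloro-3,3-dimethoxybutanoate (racemic, not isolated) | COC(=O)C(Cl)C(C)(OC)OC | intermediate
9 | methyl (Z)-2-chloro-3-methoxybut-2-enoate (methoxy trans to the ester; an E/Z mixture serves equally) | COC(=O)/C(Cl)=C(\C)OC | intermediate
10 | lithium dienolate of 9 (not isolated, geometry undefined) | [Li]OC(OC)=C(Cl)C(=C)OC | intermediate
11 | (1E)-2-chloro-1,3-dimethoxy-1-(trimethylsilyloxy)buta-1,3-diene (either C1=C2 geometry serves) | C=C(OC)/C(Cl)=C(/OC)O[Si](C)(C)C | intermediate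
12 | racemic cyclohexa-1,4-diene cycloadduct (not isolated; ring A numbering: C1=C6 and C3=C4 double bonds, C2 bearing OMe and OSiMe3, C5 a CH2) | CCCCCC1=C(C(=O)Oc2cc(CCCCC)c(C(=O)OCC=C)c(O[Si](C)(C)C(C)(C)C)c2)C(OC)(O[Si](C)(C)C)C(Cl)=C(OC)C1 | intermediate
13 | allyl 2-(tert-butyldimethylsilyloxy)-4-{[3-chloro-4-methoxy-6-pentyl-2-(trimethylsilyloxy)benzoyl]oxy}-6-pentylbenzoate (not isolated) | CCCCCc1cc(OC)c(Cl)c(O[Si](C)(C)C)c1C(=O)Oc1cc(CCCCC)c(C(=O)OCC=C)c(O[Si](C)(C)C(C)(C)C)c1 | intermediate
14 | allyl 2-(tert-butyldimethylsilyloxy)-4-[(3-chloro-2-hydroxy-4-methoxy-6-pentylbenzoyl)oxy]-6-pentylbenzoate | CCCCCc1cc(OC(=O)c2c(CCCCC)cc(OC)c(Cl)c2O)cc(O[Si](C)(C)C(C)(C)C)c1C(=O)OCC=C | intermediate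
15 | allyl 4-[(3-chloro-2-hydroxy-4-methoxy-6-pentylbenzoyl)oxy]-2-hydroxy-6-pentylbenzoate | CCCCCc1cc(OC(=O)c2c(CCCCC)cc(OC)c(Cl)c2O)cc(O)c1C(=O)OCC=C | intermediate
16 | 4-[(3-chloro-2-hydroxy-4-methoxy-6-pentylbenzoyl)oxy]-2-hydroxy-6-pentylbenzoic acid (CNP0310773.0) | CCCCCc1cc(OC(=O)c2c(CCCCC)cc(OC)c(Cl)c2O)cc(O)c1C(=O)O | target

**Total step count:** 8. **Longest linear sequence:** 6 (steps 1, 2, 3, 6, 7, 8). The diene line (steps 4 and 5) is convergent.

**Steps most likely to fail**

Step 6. The β-pentyl alkyne is a weak dienophile. The 2-chloro substituent lowers the diene HOMO and crowds the s-cis conformer, so thermal O-to-C silyl migration or decay of the diene may outrun bond formation. Aromatisation by loss of silanol instead of methanol would also leave C2 as a methyl ether.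

The fallback gives up the benzannulation for a classical depside condensation. It sets out from 3 and comes back to the route at 15.
- Commercial olivetol dimethyl ether (CCCCCc1cc(OC)cc(OC)c1) is lithiated between its two methoxy groups (n-BuLi, THF, 0 °C) and quenched with C2Cl6 to give 2-chloro-1,3-dimethoxy-5-pentylbenzene F1.
- Rieche formylation (Cl2CHOMe, TiCl4, CH2Cl2) at either of the two equivalent free positions gives 3-chloro-2,4-dimethoxy-6-pentylbenzaldehyde F2.
- BCl3 (CH2Cl2, −78 → 0 °C) removes only the methyl ether chelated to the aldehyde, giving 3-chloro-2-hydroxy-4-methoxy-6-pentylbenzaldehyde F3.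
- Pinnick oxidation (NaClO2, NaH2PO4, sulfamic acid) gives 3-chloro-2-hydroxy-4-methoxy-6-pentylbenzoic acid F4.
- F4 is condensed with the free C4 hydroxyl of 3 by (CF3CO)2O in toluene to give 15.

Step 5. The tetrasubstituted enoate may be deprotonated incompletely, silylation may go to carbon instead of oxygen, or the mixed ketene acetal may hydrolyse during isolation.

The fallback moves the O-methylation to the end of ring A construction and uses a bis(silyloxy) diene, a class in which 2-chloro members are known. It sets out from 7 and comes back at 14.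
- 7 is silylated (Me3SiCl, Et3N) to methyl 2-chloro-3-(trimethylsilyloxy)but-2-enoate F5.
- F5 is converted (LiN(iPr)2, Me3SiCl, THF, −78 °C) into 2-chloro-1-methoxy-1,3-bis(trimethylsilyloxy)buta-1,3-diene F6.
- F6 is added to 6 as in step 6, giving after acid work-up allyl 2-(tert-butyldimethylsilyloxy)-4-[(3-chloro-2,4-dihydroxy-6-pentylbenzoyl)oxy]-6-pentylbenzoate F7.
- The non-chelated ring A C4 hydroxyl, made more acidic by the neighbouring chlorine, is then methylated alone with Me3SiCHN2 (toluene/MeOH) to give 14.

Step 3. The chelated hydroxyl may be silylated slowly, and forcing conditions would expose the activated aryl ynoate to acyl transfer or alkyne-to-allene isomerisation.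

The fallback drops the isolated protecting group in favour of transient silylation. It sets out from 5 and comes back at 15, so that steps 3 and 7 fall away.
- 5 is warmed with N,O-bis(trimethylsilyl)acetamide in o-xylene to form allyl 4-(oct-2-ynoyloxy)-6-pentyl-2-(trimethylsilyloxy)benzoate F8 in the flask.
- Diene 11 is added and the cycloaddition is run as in step 6.
- The aromatised allyl 4-{[3-chloro-4-methoxy-6-pentyl-2-(trimethylsilyloxy)benzoyl]oxy}-6-pentyl-2-(trimethylsilyloxy)benzoate F9 loses both trimethylsilyl groups in the acid work-up to give 15.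

**Further compounds**
F1 | step 6 | 2-chloro-1,3-dimethoxy-5-pentylbenzene | CCCCCc1cc(OC)c(Cl)c(OC)c1
F2 | step 6 | 3-chloro-2,4-dimethoxy-6-pentylbenzaldehyde | CCCCCc1cc(OC)c(Cl)c(OC)c1C=O
F3 | step 6 | 3-chloro-2-hydroxy-4-methoxy-6-pentylbenzaldehyde | CCCCCc1cc(OC)c(Cl)c(O)c1C=O
F4 | step 6 | 3-chloro-2-hydroxy-4-methoxy-6-pentylbenzoic acid | CCCCCc1cc(OC)c(Cl)c(O)c1C(=O)O
F5 | step 5 | methyl 2-chloro-3-(trimethylsilyloxy)but-2-enoate (geometry not controlled) | COC(=O)C(Cl)=C(C)O[Si](C)(C)C
F6 | step 5 | 2-chloro-1-methoxy-1,3-bis(trimethylsilyloxy)buta-1,3-diene (geometry not controlled) | C=C(O[Si](C)(C)C)C(Cl)=C(OC)O[Si](C)(C)C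
F7 | step 5 | allyl 2-(tert-butyldimethylsilyloxy)-4-[(3-chloro-2,4-dihydroxy-6-pentylbenzoyl)oxy]-6-pentylbenzoate | CCCCCc1cc(OC(=O)c2c(CCCCC)cc(O)c(Cl)c2O)cc(O[Si](C)(C)C(C)(C)C)c1C(=O)OCC=C
F8 | step 3 | allyl 4-(oct-2-ynoyloxy)-6-pentyl-2-(trimethylsilyloxy)benzoate | CCCCCC#CC(=O)Oc1cc(CCCCC)c(C(=O)OCC=C)c(O[Si](C)(C)C)c1
F9 | step 3 | allyl 4-{[3-chloro-4-methoxy-6-pentyl-2-(trimethylsilyloxy)benzoyl]oxy}-6-pentyl-2-(trimethylsilyloxy)benzoate | CCCCCc1cc(OC(=O)c2c(CCCCC)cc(OC)c(Cl)c2O[Si](C)(C)C)cc(O[Si](C)(C)C)c1C(=O)OCC=C
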